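**Retrosynthetic overview**
1. The target is the (3R,4R) trans lactone. C3 is enolizable, so only C4 must be set by reagent control; C3 follows by equilibration to trans.
2. Lactone C(=O)–O bond (last): closed from a 4-hydroxy methyl ester whose primary alcohol is unmasked by reductive loss of an oxazolidinone. This is the same alcohol-onto-C9 closure by which seco-lignans become lactone lignans.
3. C3–C4 bond (lignan 8–8′): oxidative heterocoupling of two different C6–C3 enolates, a chiral imide enolate (trimethoxy unit) and an ester enolate (dimethoxy unit). It is the laboratory form of the oxidative 8–8′ coupling of phenylpropanoids, and the auxiliary sets C4.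
4. Imide: from 3-(3,4,5-trimethoxyphenyl)propanoic acid and (S)-4-benzyl-1,3-oxazolidin-2-one.
5. Ring order: both arenes are bought; the γ-lactone is the only ring made and it is formed in the last step.

Assumption: methyl 3-(3,4-dimethoxyphenyl)propanoate and LiN(iPr)2 solution are bought as catalogue items.

**Step 1**
Reactants: 1 3-(3,4,5-trimethoxyphenyl)propanoic acid; 2 (S)-4-benzyl-1,3-oxazolidin-2-one
Product: 4 (S)-4-benzyl-3-[3-(3,4,5-trimethoxyphenyl)propanoyl]-1,3-oxazolidin-2-one, via mixed pivalic anhydride 3 (not isolated)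
Conditions: PivCl (1.1 equiv), Et3N (2.5 equiv), THF, −20 °C, 1 h; then 2 (1.0 equiv), LiCl (1.1 equiv), −20 °C to rt, 12 h
Reagents that add atoms: pivaloyl chloride, CC(C)(C)C(=O)Cl (its acyl group is held only by intermediate 3 and leaves again as pivalic acid)
Why: Mixed-anhydride N-acylation of an Evans oxazolidinone: 1 is activated as anhydride 3 and the LiCl/Et3N-activated oxazolidinone attacks its unhindered acyl carbon; no stereocenter is formed and the auxiliary center is not touched.

**Step 2**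
Reactants: 4 (S)-4-benzyl-3-[3-(3,4,5-trimethoxyphenyl)propanoyl]-1,3-oxazolidin-2-one; 5 methyl 3-(3,4-dimethoxyphenyl)propanoate
Product: 8 methyl (3R)-3-{[(4S)-4-benzyl-2-oxo-1,3-oxazolidin-3-yl]carbonyl}-2-(3,4-dimethoxybenzyl)-4-(3,4,5-trimethoxyphenyl)butanoate (C2 epimer mixture), via imide lithium Z-enolate 6 (not isolated), via ester lithium enolate 7 (not isolated)
Conditions: 4 (1.0 equiv) + 5 (1.5 equiv), LiN(iPr)2 (2.6 equiv), THF, −78 °C, 30 min; Fe(acac)3 (2.5 equiv), −78 °C to rt, 1 h; aq. NH4Cl; chromatography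
Reagents that add atoms: none
Why: Oxidative enolate heterocoupling (one-electron oxidation of the mixed lithium enolate aggregate by the trivalent iron of Fe(acac)3, radical-to-enolate C–C bond formation, then a second one-electron oxidation), the laboratory counterpart of the oxidative 8–8′ coupling of two phenylpropanoid units; the new C3 center is set as R because the bond forms on the face of the chelated Z-enolate 6 opposite the 4-benzyl group (the sense of an Evans alkylation), while C2 forms as an epimer mixture that step 3 corrects.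

**Step 3**
Reactants: 8 methyl (3R)-3-{[(4S)-4-benzyl-2-oxo-1,3-oxazolidin-3-yl]carbonyl}-2-(3,4-dimethoxybenzyl)-4-(3,4,5-trimethoxyphenyl)butanoate
Product: 11 (3R,4R)-3-(3,4-dimethoxybenzyl)-4-(3,4,5-trimethoxybenzyl)dihydrofuran-2(3H)-one, via hydroxy ester 9 (not isolated), via lactone C3-epimer mixture 10 (not isolated)
Conditions: NaBH4 (4 equiv), THF/H2O 4:1, 0 °C to rt, 3 h; 1 M HCl work-up; crude in PhMe, DBU (1.5 equiv), 90 °C, 12 h
Reagents that add atoms: none
Why: Chemoselective borohydride cleavage of the N-acyl oxazolidinone (NaBH4 in wet THF leaves the methyl ester alone) frees the primary alcohol of 9, which closes the γ-lactone on the neighbouring ester by transesterification (the same alcohol-to-C9 closure as in lignan lactone biosynthesis), and DBU then epimerizes the enolizable C3 of 10 to the thermodynamically preferred trans isomer, so the fixed (R)-C4 dictates (R)-C3 and no center set earlier is touched.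

**Compound list**
1 | 3-(3,4,5-trimethoxyphenyl)propanoic acid | COc1cc(CCC(=O)O)cc(OC)c1OC | starting material
2 | (S)-4-benzyl-1,3-oxazolidin-2-one | O=C1N[C@@H](Cc2ccccc2)CO1 | starting material
3 | 3-(3,4,5-trimethoxyphenyl)propanoic pivalic anhydride | COc1cc(CCC(=O)OC(=O)C(C)(C)C)cc(OC)c1OC | intermediate
4 | (S)-4-benzyl-3-[3-(3,4,5-trimethoxyphenyl)propanoyl]-1,3-oxazolidin-2-one | COc1cc(CCC(=O)N2[C@@H](Cc3ccccc3)COC2=O)cc(OC)c1OC | intermediate
5 | methyl 3-(3,4-dimethoxyphenyl)propanoate | COC(=O)CCc1ccc(OC)c(OC)c1 | starting material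
6 | lithium (1Z)-1-[(4S)-4-benzyl-2-oxo-1,3-oxazolidin-3-yl]-3-(3,4,5-trimethoxyphenyl)prop-1-en-1-olate | [Li+].[O-]/C(=C\Cc1cc(OC)c(OC)c(OC)c1)N1[C@@H](Cc2ccccc2)COC1=O | intermediate
7 | lithium 1-methoxy-3-(3,4-dimethoxyphenyl)prop-1-en-1-olate (geometry not specified) | [Li+].[O-]C(OC)=CCc1ccc(OC)c(OC)c1 | intermediate
8 | methyl (3R)-3-{[(4S)-4-benzyl-2-oxo-1,3-oxazolidin-3-yl]carbonyl}-2-(3,4-dimethoxybenzyl)-4-(3,4,5-trimethoxyphenyl)butanoate (C2 epimers) | COC(=O)C(Cc1ccc(OC)c(OC)c1)[C@@H](Cc1cc(OC)c(OC)c(OC)c1)C(=O)N1[C@@H](Cc2ccccc2)COC1=O | intermediate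
9 | methyl (3R)-2-(3,4-dimethoxybenzyl)-3-(hydroxymethyl)-4-(3,4,5-trimethoxyphenyl)butanoate (C2 epimers) | COC(=O)C(Cc1ccc(OC)c(OC)c1)[C@@H](Cc1cc(OC)c(OC)c(OC)c1)CO | intermediate
10 | (4R)-3-(3,4-dimethoxybenzyl)-4-(3,4,5-trimethoxybenzyl)dihydrofuran-2(3H)-one (cis/trans mixture at C3) | COc1ccc(CC2C(=O)OC[C@@H]2Cc2cc(OC)c(OC)c(OC)c2)cc1OC | intermediate
11 | (3R,4R)-3-(3,4-dimethoxybenzyl)-4-(3,4,5-trimethoxybenzyl)dihydrofuran-2(3H)-one (trans) | COc1ccc(C[C@H]2C(=O)OC[C@@H]2Cc2cc(OC)c(OC)c(OC)c2)cc1OC | target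

**Totals**
Total step count: 3. Longest linear sequence: 3 steps (1 → 4 → 8 → 11).

**Steps most likely to fail, with fallbacks**

Step 2 (most risky). Homodimers of 6 and 7 compete with the heterocoupling, and any bond formation on the wrong face of 6 ends up as the enantiomer of 11. Compound 8 is therefore chromatographed so that only the two (3R) epimers go forward, and the ee of 11 is checked by chiral HPLC. Fallback, setting out from 4 through its enolate 6 and coming back at 11: give up the oxidative coupling and attach the two arms one after the other. Enolate 6 (LiN(iPr)2, THF, −78 °C) is alkylated with tert-butyl bromoacetate (Evans alkylation) to the succinate tert-butyl (3R)-4-[(4S)-4-benzyl-2-oxo-1,3-oxazolidin-3-yl]-4-oxo-3-(3,4,5-trimethoxybenzyl)butanoate F1. LiBH4 (THF, 1 equiv MeOH, 0 °C) removes the auxiliary and leaves the tert-butyl ester, giving the hydroxy ester tert-butyl (3R)-3-(hydroxymethyl)-4-(3,4,5-trimethoxyphenyl)butanoate F2. TsOH in toluene at 80 °C closes it to the lactone (4R)-4-(3,4,5-trimethoxybenzyl)dihydrofuran-2(3H)-one F3. LiN(SiMe3)2 (THF, −78 °C) gives the enolate lithium (3R)-3-(3,4,5-trimethoxybenzyl)-2,3-dihydrofuran-5-olate F4, and 3,4-dimethoxybenzyl bromide enters trans to the C4 substituent to give 11.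

Step 3. The hindered imide may be reduced slowly, hydride may open the auxiliary ring, or the lactone may be over-reduced to the diol. DBU may also leave some cis isomer, which is removed by chromatography or recrystallization. Fallback, setting out from 8 and coming back at 9: remove the auxiliary by hydrolysis instead of reduction. LiOH/H2O2 (THF/H2O, 0 °C) gives the peracid (2R)-4-(3,4-dimethoxyphenyl)-3-(methoxycarbonyl)-2-(3,4,5-trimethoxybenzyl)butaneperoxoic acid F5, which Na2SO3 reduces in the same flask to the acid (2R)-4-(3,4-dimethoxyphenyl)-3-(methoxycarbonyl)-2-(3,4,5-trimethoxybenzyl)butanoic acid F6. BH3·SMe2 (THF, 0 °C) reduces the free acid but not the methyl ester and delivers hydroxy ester 9. Compound 9 is closed with catalytic TsOH in toluene to 10 and epimerized with DBU to 11 as in step 3.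

Step 1. The mixed anhydride may acylate sluggishly or transfer the pivaloyl group to 2. Fallback, setting out from 1 and coming back at 4: convert 1 with (COCl)2 and catalytic DMF in CH2Cl2 into the isolated acid chloride 3-(3,4,5-trimethoxyphenyl)propanoyl chloride F7, then acylate 2 with it (Et3N, catalytic DMAP, CH2Cl2, 0 °C to rt) to reach 4.

**Further compounds**
F1 | step 2 | tert-butyl (3R)-4-[(4S)-4-benzyl-2-oxo-1,3-oxazolidin-3-yl]-4-oxo-3-(3,4,5-trimethoxybenzyl)butanoate | CC(C)(C)OC(=O)C[C@@H](Cc1cc(OC)c(OC)c(OC)c1)C(=O)N1[C@@H](Cc2ccccc2)COC1=O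
F2 | step 2 | tert-butyl (3R)-3-(hydroxymethyl)-4-(3,4,5-trimethoxyphenyl)butanoate | CC(C)(C)OC(=O)C[C@@H](Cc1cc(OC)c(OC)c(OC)c1)CO
F3 | step 2 | (4R)-4-(3,4,5-trimethoxybenzyl)dihydrofuran-2(3H)-one | O=C1C[C@@H](Cc2cc(OC)c(OC)c(OC)c2)CO1
F4 | step 2 | lithium (3R)-3-(3,4,5-trimethoxybenzyl)-2,3-dihydrofuran-5-olate | [Li+].[O-]C1=C[C@@H](Cc2cc(OC)c(OC)c(OC)c2)CO1
F5 | step 3 | (2R)-4-(3,4-dimethoxyphenyl)-3-(methoxycarbonyl)-2-(3,4,5-trimethoxybenzyl)butaneperoxoic acid (C3 epimers) | COC(=O)C(Cc1ccc(OC)c(OC)c1)[C@@H](Cc1cc(OC)c(OC)c(OC)c1)C(=O)OO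
F6 | step 3 | (2R)-4-(3,4-dimethoxyphenyl)-3-(methoxycarbonyl)-2-(3,4,5-trimethoxybenzyl)butanoic acid (C3 epimers) | COC(=O)C(Cc1ccc(OC)c(OC)c1)[C@@H](Cc1cc(OC)c(OC)c(OC)c1)C(=O)O
F7 | step 1 | 3-(3,4,5-trimethoxyphenyl)propanoyl chloride | COc1cc(CCC(=O)Cl)cc(OC)c1OC
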